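You read the flask at 25 min, and the number to carry is the fraction of substrate left, not the fraction made.

substrate 22 mM; gas phase 1.1 mM (held); free catalyst 0.48 mM; time 25 min

    substrate + dissolved gas + free catalyst ⇌ free catalyst + product (K1 = 18000 M⁻¹, k1 = 4700 M⁻² s⁻¹)
    gas phase ⇌ dissolved gas, rate k2*(csat - [dissolved gas]) (k2 = 0.021 s⁻¹, csat = 1.1 mM)
    free catalyst → spent catalyst (k3 = 0.0020 s⁻¹)

- at the start none of the gas is dissolved
- run time (flask): 25 min

* product at 25 min, in percent of the substrate charged
* concentration of dissolved gas in solution at 6.0 min, in percent of saturation
* the change that raises the amount of product at 25 min, in percent of the substrate charged most ("none" if none brings more than 2 percentage points) (Tuesday's / Sunday's / Thursday's / none)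
* amount of product at 25 min, in percent of the substrate charged, after Thursday's

- Tuesday's: doubling the amount of free catalyst, all else as stated
- Sunday's: doubling the transfer coefficient of step 2, all else as stated
- Thursday's: doubling the saturation concentration of gas phase, all else as stated

Here is my own reckoning. Free catalyst decays by itself, to 4.98% of its charge at 25 min. The forward half-life of dissolved gas in the catalytic step, 0.23 min at the charges, is short against the run, and so is the half-life of transfer, 0.550 min, so you may take a quasi-steady state: c(dissolved gas) = T·csat/(T + r). Here T is the transfer coefficient, and r is the catalytic rate constant times c(free catalyst) times a mean c(substrate), which I guess at 15.4 mM.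

The fractional loss of substrate per second is then (r/mean)·T·csat/(T + r). Integrating while r decays with d, the first-order decay constant of free catalyst, gives T·csat/(d·mean)·ln[(T + r at start)/(T + r at reading)] = 0.673. Call this the reach: the logarithm of substrate charged over substrate left.

So 51.0% stays and the yield is 49.0%. Equilibrium at saturation leaves 4.81%, less than that, so I drop the way back. At 6.0 min the balance gives 55.4%. Doubling csat doubles the reach at this mean, so 74.0%, and the best change is Thursday's.

The forecast, which “puts transfer and reaction in series”, says 45% (43% to 47%), 51% (48% to 54%), Thursday's, and 72% (69% to 75%). Its yield is lower than mine, its saturation is lower than mine, and its yield after Thursday's is lower than mine; we pick the same change.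

The flask gives 45.0%, 51.3%, Thursday's (a gain of 27 percentage points, against 15 points for Tuesday's and 9.2 points for Sunday's), and 72.4%. The forecast holds on each question, and my yield stands higher than the flask's.

Left on, this flask still keeps more substrate than the equilibrium share. At 25.0 min it holds 4.98% of its free catalyst. After 250 min it holds 0% free catalyst, 48.0% product and 52.0% substrate, so the extra time brings 3.0 points. My reach, taken to that time, grows to 0.732, which lowers my fraction left by 2.9 points.

For the neighbour charged with 37 mM substrate, the same mean fraction gives a reach of 0.535, so 58.6% left. That neighbour keeps 63% and yields 37.3%.

Its constants are those of an exercise; the rest is arithmetic.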